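## Structural features

The target is a 2-arylbenzofuran with no stereocentre. Ring A (the benzo ring) carries hydroxyls at C4 and C6 and a 1,1-dimethylallyl (2-methylbut-3-en-2-yl) group at C7. It is joined through C2–C1' to a resorcinol ring B' with hydroxyls at C3' and C5' and prenyl groups at C2' and C6'. Both ortho positions of the C2–C1' bond are therefore substituted, and the quaternary carbon on C7 sits between O1 and the C6 oxygen. No stereocentres stand next to each other; every problem is one of regiochemistry and crowding. The fragile parts are the three alkenes and the four phenols: each phenol is ortho to an allylic side chain, so acid closes chromans on ring B' or a dihydrofuran from the C6 hydroxyl, and the electron-rich rings oxidize easily. The real difficulties are the hindered C2–C1' junction, placing the prenyl groups on C2'/C6' and not on C4' (between the two oxygens), and the tertiary allyl group on C7. The key step exploits C3a of ring A: it is ortho to O1 and to the C4 oxygen, para to the C6 oxygen, and the only unsubstituted ortho carbon of the aryl ether, so it can attack an aldehyde carbon (the future C3) under weak acid. C5 is activated by the same three oxygens, so the selectivity for C3a rests on reach, not on intrinsic nucleophilicity.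

## Logic of the disconnections

23 ⇒ 22. Four O–Si bonds are cut. Silyl ethers are the only phenol protection here that leaves without acid, hydrogen or oxidant. The forward step needs buffered fluoride and exclusion of air.

22 ⇒ 20. The C3–C3a bond is cut and water is added back across C2–C3. This opens the furan ring and turns C2 into an sp3 carbon that already holds O1 and ring B', so the crowded C2–C1' bond never has to be made by coupling. The forward step demands that the aldehyde be attacked by C3a only: not by the prenyl alkenes of ring B', and not by C5 of a second molecule. The design of 20 is therefore tightened in three ways: it is made last and used without storage, the closure uses a weak Brønsted acid, and it is run at high dilution. The structures of 20 and 22 were checked atom by atom against 23 and needed no correction.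

20 ⇒ 18. The aldehyde is taken back to a methyl ester. The α-hydrogen of 20 is activated by aryl, aryloxy and formyl groups, so this oxidation level should appear only one step before use. The forward step must stop at the aldehyde.

18 ⇒ 7 + 17. The O1–C2 ether bond is cut, which divides the molecule into two ring fragments of similar size. The forward step is an SN2 displacement at a crowded benzylic α-carbon by a phenoxide with a tertiary ortho substituent, and it must go at oxygen, not carbon.

17 ⇒ 15 ⇒ 12 + 13 ⇒ 10 ⇒ 8. The C–Br bond at the α-carbon is cut first, then the two aryl–CH2 bonds at C2' and C6', then the two aryl–Br bonds, then two O–Si bonds. Halogenation of a 1,3-dioxygenated ring goes para to oxygen and avoids the carbon between two bulky silyloxy groups, which fixes the prenyl positions. Cross-coupling then delivers the linear prenyl group. The forward steps demand a twofold coupling at crowded carbons and an enolate bromination that leaves the alkenes alone.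

7 ⇒ 5 ⇒ 3 + 4 ⇒ 1. The C7–C(quaternary) bond is cut by a [3,3] shift back to an O-prenyl ether, then the O–C bond, then two O–Si bonds. The sigmatropic shift inverts the allyl unit and places its tertiary end ortho to oxygen, and the symmetry of 5 makes both ortho carbons the same. The forward step must stop at the ortho product.

## Other disconnections considered

Alternative 1: The cut runs through ring B' at C1'–C6' and C4'–C5', so ring B' is carried as a cyclohexane-1,3-dione. Forward, dimethyl malonate A2 would add in a Michael reaction to the benzofuranyl enone A1, and the methyl ketone enolate would then acylate on a malonate ester to give dione A3.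
- In favour: this is the classical dihydroresorcinol annulation under alkoxide alone, and the C2–C1' bond exists before either ortho substituent.
- Against: A3 is two hydrogens short of a resorcinol, so a dehydrogenation must be run on a molecule that carries alkenes and an electron-rich benzofuran.
- Against: the prenyl groups belong on C2' and C6', each α to one carbonyl only, while the acidic carbon between the carbonyls is C4', which must stay bare. The ester on C6' steers one alkylation; the other needs an enol ether and a kinetic α'-enolate (Stork–Danheiser type).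
- Against: the ring A methoxymethyl ethers would have to leave under acid next to the 1,1-dimethylallyl group.
- Comparison: on mechanism its key step is more certain than step 10 and has no alkene competitor, so it is the better there. On structure it leaves the hardest features of ring B' for later, whereas 15 already has them. On step economy it still needs the ring A chemistry of steps 1 to 3, and the steps after A3 (decarboxylation, two alkylations, aromatization, deprotection) should outnumber the two-step end-game chosen.

Alternative 2: The cut is C5–C6 of ring A, opened to furan keto ester A4. Forward, the acetyl enolate would attack the side-chain ester in a six-membered Claisen condensation. The cyclic 1,3-diketone is a tautomer of the 4,6-diol and should aromatize without oxidant to A5.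
- In favour: ring A appears at the right oxidation level, and the C7 group could come from an ester enolate Claisen rearrangement instead of a hot aryl Claisen. There is no statistical protection and no aldehyde facing prenyl alkenes.
- Against: A4 is a demanding 2,3,5-trisubstituted furan whose C5–aryl bond has the same two ortho prenyl groups.
- Against: the ester carbonyl is neopentyl-like, and the more acidic hydrogen is α to the ester, so the productive enolate forms only by equilibration.
- Against: the ring B' methoxymethyl ethers of A5 must finally be cleaved by acid with four phenols and three alkenes present.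
- Comparison: on oxidation-state economy and on avoiding the crowded etherification of step 8 it is the equal or the better. On mechanism both are ordinary polar closures. Its end-game is worse (acid, not fluoride), and it should be longer because the furan and the hindered C–aryl bond must be built.

Alternative 3: The cut removes C2'–C3', C3'–C4' and C5'–C6' of ring B'. Forward, cyclobutenone A6 would open thermally to a vinylketene, add (triisopropylsilyloxy)acetylene A7 in a [2+2] step, open again, and close by 6π electrocyclization and tautomerization to A8 (Danheiser benzannulation).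
- In favour: every position of ring B' is fixed by the pericyclic cascade, no acid, base or metal is needed, and the C2–C1' bond is present from the start. Only silyl ethers are used, so the fluoride end-game equals the chosen one.
- Against: A6 is a 2,3,4-trisubstituted cyclobutenone with a prenyl-bearing sp3 carbon and has no short route.
- Against: A7 is a sensitive terminal siloxyalkyne, and the vinylketene carries alkenes and allylic hydrogens within reach.
- Against: ring A with its C7 group must still be made.
- Comparison: on regiochemical certainty for ring B' it equals or betters steps 5 and 6, and it has no Prins competitor, which is better. The risk moves to the synthesis of A6, and the step count should be higher.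

Key step: step 10

Remark: methyl 3,5-dihydroxyphenylacetate (8) is taken as a purchased compound; from the acid, one Fischer esterification would be added. The stereocentres that appear in 6 and in 17 to 21 are racemic and are erased on the way.

## Route

Step 1
Reactants: 1 phloroglucinol
Product: 3 3,5-bis(triisopropylsilyloxy)phenol, via monosilyl ether 2 (not isolated)
Conditions: TIPSCl (2.0 equiv), imidazole (4 equiv), DMF, 0 °C to rt
Reagents that add atoms: triisopropylsilyl chloride, CC(C)[Si](Cl)(C(C)C)C(C)C
Why: Phenol silylation with a silyl chloride and imidazole; two equivalents should make 3 the main part of a statistical mixture, separable by chromatography, with 2 re-silylated; the bulky group is chosen to survive carbonate bases, 185 °C and weak acid.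

Step 2
Reactants: 3 3,5-bis(triisopropylsilyloxy)phenol; 4 prenyl bromide (1-bromo-3-methylbut-2-ene)
Product: 5 1-(3-methylbut-2-en-1-yloxy)-3,5-bis(triisopropylsilyloxy)benzene
Conditions: K2CO3, acetone, reflux
Reagents that add atoms: none
Why: Williamson ether synthesis (SN2 at the primary allylic bromide); with the other two oxygens silylated the phenoxide has no polyanion character, so O-alkylation should prevail over C-alkylation.

Step 3
Reactants: 5 1-(3-methylbut-2-en-1-yloxy)-3,5-bis(triisopropylsilyloxy)benzene
Product: 7 2-(2-methylbut-3-en-2-yl)-3,5-bis(triisopropylsilyloxy)phenol, via ortho-dienone 6 (not isolated)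
Conditions: PhNEt2, 185 °C, sealed tube, Ar
Reagents that add atoms: none
Why: Aromatic Claisen rearrangement: the [3,3] shift bonds the tertiary allyl terminus to the ortho carbon (dienone 6) and enolization gives 7; both ortho carbons are equivalent by symmetry, and the basic amine solvent suppresses acid-catalysed ring closure of the product.

Step 4
Reactants: 8 methyl 3,5-dihydroxyphenylacetate
Product: 10 methyl 2-[3,5-bis(triisopropylsilyloxy)phenyl]acetate, via monosilyl ether 9 (not isolated)
Conditions: TIPSCl (2.3 equiv), imidazole, DMF, rt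
Reagents that add atoms: triisopropylsilyl chloride, CC(C)[Si](Cl)(C(C)C)C(C)C
Why: Exhaustive silylation of both phenols with silyl chloride and imidazole; the methyl ester is inert under these conditions.

Step 5
Reactants: 10 methyl 2-[3,5-bis(triisopropylsilyloxy)phenyl]acetate
Product: 12 methyl 2-[2,6-dibromo-3,5-bis(triisopropylsilyloxy)phenyl]acetate, via monobromide 11 (not isolated)
Conditions: NBS (2.1 equiv), MeCN, 0 °C to rt, dark
Reagents that add atoms: N-bromosuccinimide, O=C1CCC(=O)N1Br
Why: Electrophilic aromatic bromination; C2 and C6 are each ortho to one silyloxy group and para to the other, whereas C4 is buried between two triisopropylsilyloxy groups, so the 2,6-dibromide is expected; no strong acid is formed.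

Step 6
Reactants: 12 methyl 2-[2,6-dibromo-3,5-bis(triisopropylsilyloxy)phenyl]acetate; 13 tributyl(3-methylbut-2-en-1-yl)stannane (2.6 equiv)
Product: 15 methyl 2-[2,6-bis(3-methylbut-2-en-1-yl)-3,5-bis(triisopropylsilyloxy)phenyl]acetate, via monoprenyl bromide 14 (not isolated)
Conditions: Pd(PPh3)4 (10 mol%), DMF, 100 °C; aq. KF work-up
Reagents that add atoms: none
Why: Twofold Stille coupling (oxidative addition to zerovalent palladium, transmetallation of the allylstannane, reductive elimination at the unsubstituted allyl terminus) should give the linear prenyl arene under neutral conditions that spare the silyl ethers and the enolizable ester.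

Step 7
Reactants: 15 methyl 2-[2,6-bis(3-methylbut-2-en-1-yl)-3,5-bis(triisopropylsilyloxy)phenyl]acetate
Product: 17 methyl 2-bromo-2-[2,6-bis(3-methylbut-2-en-1-yl)-3,5-bis(triisopropylsilyloxy)phenyl]acetate (racemic), via lithium enolate 16 (not isolated)
Conditions: LiN(i-Pr)2, THF, −78 °C; then added to BrCl2CCCl2Br, THF, −78 °C
Reagents that add atoms: 1,2-dibromo-1,1,2,2-tetrachloroethane, ClC(Cl)(Br)C(Cl)(Cl)Br
Why: α-Halogenation of an ester enolate with a positive-bromine donor; the pre-formed enolate 16 should react at −78 °C far faster than the prenyl alkenes or the arene, and inverse addition limits the proton exchange that leads to dibromination.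

Step 8
Reactants: 7 2-(2-methylbut-3-en-2-yl)-3,5-bis(triisopropylsilyloxy)phenol; 17 methyl 2-bromo-2-[2,6-bis(3-methylbut-2-en-1-yl)-3,5-bis(triisopropylsilyloxy)phenyl]acetate
Product: 18 methyl 2-[2,6-bis(3-methylbut-2-en-1-yl)-3,5-bis(triisopropylsilyloxy)phenyl]-2-[2-(2-methylbut-3-en-2-yl)-3,5-bis(triisopropylsilyloxy)phenoxy]acetate (racemic)
Conditions: Cs2CO3, MeCN, 25 to 40 °C
Reagents that add atoms: none
Why: Williamson-type SN2 displacement of an α-bromo ester, activated by the adjacent carbonyl, by the caesium phenoxide of 7; there is no β-hydrogen, so elimination cannot compete; the new stereocentre is racemic and is erased in step 10.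

Step 9
Reactants: 18 methyl 2-[2,6-bis(3-methylbut-2-en-1-yl)-3,5-bis(triisopropylsilyloxy)phenyl]-2-[2-(2-methylbut-3-en-2-yl)-3,5-bis(triisopropylsilyloxy)phenoxy]acetate
Product: 20 2-[2,6-bis(3-methylbut-2-en-1-yl)-3,5-bis(triisopropylsilyloxy)phenyl]-2-[2-(2-methylbut-3-en-2-yl)-3,5-bis(triisopropylsilyloxy)phenoxy]acetaldehyde (racemic), via aluminium hemiacetal 19 (not isolated)
Conditions: i-Bu2AlH (1.2 equiv), CH2Cl2, −78 °C; MeOH, then aq. potassium sodium tartrate
Reagents that add atoms: none
Why: Partial reduction of an ester by i-Bu2AlH: the tetrahedral aluminium hemiacetal 19, held at −78 °C by chelation to the α-aryloxy oxygen, should collapse to the aldehyde only on work-up; 20 is used at once because its α-hydrogen is triply activated.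

Step 10
Reactants: 20 2-[2,6-bis(3-methylbut-2-en-1-yl)-3,5-bis(triisopropylsilyloxy)phenyl]-2-[2-(2-methylbut-3-en-2-yl)-3,5-bis(triisopropylsilyloxy)phenoxy]acetaldehyde
Product: 22 2-[2,6-bis(3-methylbut-2-en-1-yl)-3,5-bis(triisopropylsilyloxy)phenyl]-7-(2-methylbut-3-en-2-yl)-4,6-bis(triisopropylsilyloxy)-1-benzofuran, via 3-hydroxy-2,3-dihydrobenzofuran 21 (not isolated)
Conditions: PPTS (20 mol%), 4 Å MS, ClCH2CH2Cl (0.01 M), 60 °C
Reagents that add atoms: none
Why: Pyridinium tosylate protonates the aldehyde, C3a attacks the carbonyl carbon (Friedel–Crafts hydroxyalkylation) and rearomatization gives carbinol 21. Under the same acid 21 ionizes at C3, a benzylic position stabilized by the C4 and C6 oxygens, and loss of the C2 hydrogen gives the aromatic furan. The closest known reaction type is the acid-mediated cyclodehydration of α-aryloxy aldehydes and ketones to benzofurans. The one ring closes in the 5-exo-trig mode with respect to the carbonyl group (5-enolendo if ring A is counted as the enol ether partner), forming the C3–C3a bond. No stereocentre remains: the carbinol centre of 21 and the centre at C2 are both lost on dehydration. Regioselectivity on ring A is secured because the other ortho carbon carries the 1,1-dimethylallyl group and C5 cannot reach the aldehyde. Chemoselectivity over a six-membered carbonyl-ene or Prins attack by a flanking prenyl alkene is sought by using a weak Brønsted acid in place of a Lewis acid, relying on the higher nucleophilicity of the tri-oxygenated arene. High dilution suppresses intermolecular attack at C5, and the triisopropylsilyl ethers should tolerate this acid.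

Step 11
Reactants: 22 2-[2,6-bis(3-methylbut-2-en-1-yl)-3,5-bis(triisopropylsilyloxy)phenyl]-7-(2-methylbut-3-en-2-yl)-4,6-bis(triisopropylsilyloxy)-1-benzofuran
Product: 23 2-[3,5-dihydroxy-2,6-bis(3-methylbut-2-en-1-yl)phenyl]-7-(2-methylbut-3-en-2-yl)-1-benzofuran-4,6-diol
Conditions: Bu4NF (4.4 equiv), AcOH (4.4 equiv), THF, 0 °C, Ar
Reagents that add atoms: none
Why: Fluoride cleaves the four aryl O–Si bonds (strong Si–F bond, phenoxide leaving groups); acetic acid buffers the phenoxides so that the electron-rich tetraphenol should not oxidize, and no acid strong enough to close a chroman or dihydrofuran ring is present.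

## Compound list

1 | phloroglucinol | Oc1cc(O)cc(O)c1 | starting material
2 | 5-(triisopropylsilyloxy)benzene-1,3-diol | Oc1cc(O)cc(O[Si](C(C)C)(C(C)C)C(C)C)c1 | intermediate
3 | 3,5-bis(triisopropylsilyloxy)phenol | Oc1cc(O[Si](C(C)C)(C(C)C)C(C)C)cc(O[Si](C(C)C)(C(C)C)C(C)C)c1 | intermediate
4 | prenyl bromide (1-bromo-3-methylbut-2-ene) | CC(C)=CCBr | starting material
5 | 1-(3-methylbut-2-en-1-yloxy)-3,5-bis(triisopropylsilyloxy)benzene | CC(C)=CCOc1cc(O[Si](C(C)C)(C(C)C)C(C)C)cc(O[Si](C(C)C)(C(C)C)C(C)C)c1 | intermediate
6 | 6-(2-methylbut-3-en-2-yl)-3,5-bis(triisopropylsilyloxy)cyclohexa-2,4-dien-1-one (racemic) | C=CC(C)(C)C1C(=O)C=C(O[Si](C(C)C)(C(C)C)C(C)C)C=C1O[Si](C(C)C)(C(C)C)C(C)C | intermediate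
7 | 2-(2-methylbut-3-en-2-yl)-3,5-bis(triisopropylsilyloxy)phenol | C=CC(C)(C)c1c(O)cc(O[Si](C(C)C)(C(C)C)C(C)C)cc1O[Si](C(C)C)(C(C)C)C(C)C | intermediate
8 | methyl 3,5-dihydroxyphenylacetate | COC(=O)Cc1cc(O)cc(O)c1 | starting material
9 | methyl 2-[3-hydroxy-5-(triisopropylsilyloxy)phenyl]acetate | COC(=O)Cc1cc(O)cc(O[Si](C(C)C)(C(C)C)C(C)C)c1 | intermediate
10 | methyl 2-[3,5-bis(triisopropylsilyloxy)phenyl]acetate | COC(=O)Cc1cc(O[Si](C(C)C)(C(C)C)C(C)C)cc(O[Si](C(C)C)(C(C)C)C(C)C)c1 | intermediate
11 | methyl 2-[2-bromo-3,5-bis(triisopropylsilyloxy)phenyl]acetate | COC(=O)Cc1cc(O[Si](C(C)C)(C(C)C)C(C)C)cc(O[Si](C(C)C)(C(C)C)C(C)C)c1Br | intermediate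
12 | methyl 2-[2,6-dibromo-3,5-bis(triisopropylsilyloxy)phenyl]acetate | COC(=O)Cc1c(Br)c(O[Si](C(C)C)(C(C)C)C(C)C)cc(O[Si](C(C)C)(C(C)C)C(C)C)c1Br | intermediate
13 | tributyl(3-methylbut-2-en-1-yl)stannane | CCCC[Sn](CCCC)(CCCC)CC=C(C)C | starting material
14 | methyl 2-[2-bromo-6-(3-methylbut-2-en-1-yl)-3,5-bis(triisopropylsilyloxy)phenyl]acetate | COC(=O)Cc1c(Br)c(O[Si](C(C)C)(C(C)C)C(C)C)cc(O[Si](C(C)C)(C(C)C)C(C)C)c1CC=C(C)C | intermediate
15 | methyl 2-[2,6-bis(3-methylbut-2-en-1-yl)-3,5-bis(triisopropylsilyloxy)phenyl]acetate | COC(=O)Cc1c(CC=C(C)C)c(O[Si](C(C)C)(C(C)C)C(C)C)cc(O[Si](C(C)C)(C(C)C)C(C)C)c1CC=C(C)C | intermediate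
16 | lithium enolate of 15 (enolate geometry not defined) | COC(O[Li])=Cc1c(CC=C(C)C)c(O[Si](C(C)C)(C(C)C)C(C)C)cc(O[Si](C(C)C)(C(C)C)C(C)C)c1CC=C(C)C | intermediate
17 | methyl 2-bromo-2-[2,6-bis(3-methylbut-2-en-1-yl)-3,5-bis(triisopropylsilyloxy)phenyl]acetate (racemic) | COC(=O)C(Br)c1c(CC=C(C)C)c(O[Si](C(C)C)(C(C)C)C(C)C)cc(O[Si](C(C)C)(C(C)C)C(C)C)c1CC=C(C)C | intermediate
18 | methyl 2-[2,6-bis(3-methylbut-2-en-1-yl)-3,5-bis(triisopropylsilyloxy)phenyl]-2-[2-(2-methylbut-3-en-2-yl)-3,5-bis(triisopropylsilyloxy)phenoxy]acetate (racemic) | C=CC(C)(C)c1c(O[Si](C(C)C)(C(C)C)C(C)C)cc(O[Si](C(C)C)(C(C)C)C(C)C)cc1OC(C(=O)OC)c1c(CC=C(C)C)c(O[Si](C(C)C)(C(C)C)C(C)C)cc(O[Si](C(C)C)(C(C)C)C(C)C)c1CC=C(C)C | intermediate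
19 | diisobutylaluminium hemiacetal of 18 (mixture of diastereomers) | C=CC(C)(C)c1c(O[Si](C(C)C)(C(C)C)C(C)C)cc(O[Si](C(C)C)(C(C)C)C(C)C)cc1OC(C(OC)O[Al](CC(C)C)CC(C)C)c1c(CC=C(C)C)c(O[Si](C(C)C)(C(C)C)C(C)C)cc(O[Si](C(C)C)(C(C)C)C(C)C)c1CC=C(C)C | intermediate
20 | 2-[2,6-bis(3-methylbut-2-en-1-yl)-3,5-bis(triisopropylsilyloxy)phenyl]-2-[2-(2-methylbut-3-en-2-yl)-3,5-bis(triisopropylsilyloxy)phenoxy]acetaldehyde (racemic) | C=CC(C)(C)c1c(O[Si](C(C)C)(C(C)C)C(C)C)cc(O[Si](C(C)C)(C(C)C)C(C)C)cc1OC(C=O)c1c(CC=C(C)C)c(O[Si](C(C)C)(C(C)C)C(C)C)cc(O[Si](C(C)C)(C(C)C)C(C)C)c1CC=C(C)C | intermediate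
21 | 2-[2,6-bis(3-methylbut-2-en-1-yl)-3,5-bis(triisopropylsilyloxy)phenyl]-7-(2-methylbut-3-en-2-yl)-4,6-bis(triisopropylsilyloxy)-2,3-dihydro-1-benzofuran-3-ol (mixture of diastereomers) | C=CC(C)(C)c1c(O[Si](C(C)C)(C(C)C)C(C)C)cc(O[Si](C(C)C)(C(C)C)C(C)C)c2c1OC(c1c(CC=C(C)C)c(O[Si](C(C)C)(C(C)C)C(C)C)cc(O[Si](C(C)C)(C(C)C)C(C)C)c1CC=C(C)C)C2O | intermediate
22 | 2-[2,6-bis(3-methylbut-2-en-1-yl)-3,5-bis(triisopropylsilyloxy)phenyl]-7-(2-methylbut-3-en-2-yl)-4,6-bis(triisopropylsilyloxy)-1-benzofuran | C=CC(C)(C)c1c(O[Si](C(C)C)(C(C)C)C(C)C)cc(O[Si](C(C)C)(C(C)C)C(C)C)c2cc(-c3c(CC=C(C)C)c(O[Si](C(C)C)(C(C)C)C(C)C)cc(O[Si](C(C)C)(C(C)C)C(C)C)c3CC=C(C)C)oc12 | intermediate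
23 | 2-[3,5-dihydroxy-2,6-bis(3-methylbut-2-en-1-yl)phenyl]-7-(2-methylbut-3-en-2-yl)-1-benzofuran-4,6-diol | C=CC(C)(C)c1c(O)cc(O)c2cc(-c3c(CC=C(C)C)c(O)cc(O)c3CC=C(C)C)oc12 | target

## Step count and least certain steps

Total: 11 steps. Longest linear sequence: 8 steps (steps 4 to 11, from 8 to 23). The ring A branch (steps 1 to 3) joins at step 8.

Step 10 (key step). The most likely failure is attack on the activated aldehyde by a flanking prenyl alkene of ring B' (six-membered carbonyl-ene or Prins closure) in competition with the five-membered Friedel–Crafts closure. Intermolecular hydroxyalkylation at C5 and slow conversion under so weak an acid are lesser risks. A stronger activator such as BF3·OEt2 at −78 °C would speed both pathways. The fallback removes the competitor by bringing in the prenyl groups after ring closure. It sets out from 12 and comes back at 22. Enolate bromination of 12 as in step 7 would give methyl 2-bromo-2-[2,6-dibromo-3,5-bis(triisopropylsilyloxy)phenyl]acetate F1. Etherification with 7 as in step 8 would give methyl 2-[2,6-dibromo-3,5-bis(triisopropylsilyloxy)phenyl]-2-[2-(2-methylbut-3-en-2-yl)-3,5-bis(triisopropylsilyloxy)phenoxy]acetate F2. Reduction with i-Bu2AlH as in step 9 would give the corresponding acetaldehyde F3. Acid cyclodehydration, now free of ring B' alkenes and open to stronger acids, would give 2-[2,6-dibromo-3,5-bis(triisopropylsilyloxy)phenyl]-7-(2-methylbut-3-en-2-yl)-4,6-bis(triisopropylsilyloxy)-1-benzofuran F4. Twofold Stille coupling with 13 under the conditions of step 6 would return to 22.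

Step 8. The displacement joins a phenoxide with a tertiary ortho group to a secondary benzylic carbon flanked by two ortho prenyl groups, so it may be slow. Slow substitution would let C-alkylation of the ambident phenoxide, bromine transfer from 17 to the electron-rich phenoxide (reductive debromination), or base-induced loss of a silyl group take over. The fallback avoids the carbonate base, the free phenoxide and the bromide, and so also covers a failure of step 7. It sets out from 15 and comes back at 18. Enolate hydroxylation of 15 (KN(SiMe3)2, then 2-(phenylsulfonyl)-3-phenyloxaziridine, THF, −78 °C) would give methyl 2-hydroxy-2-[2,6-bis(3-methylbut-2-en-1-yl)-3,5-bis(triisopropylsilyloxy)phenyl]acetate F5. Mitsunobu etherification of F5 with 7 (PPh3, DIAD, toluene, 0 °C to rt) would give 18.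

Step 3. At 185 °C the ortho-dienone may undergo a further Cope shift to the carbon between the two silyloxy groups before it enolizes. The product phenol may also rearrange further or cyclize onto its own vinyl group on prolonged heating. The fallback installs the tertiary allyl group by cross-coupling. It sets out from 3 and comes back at 7. Ortho-bromination of 3 (NBS, catalytic i-Pr2NH, CH2Cl2, −78 °C) would give 2-bromo-3,5-bis(triisopropylsilyloxy)phenol F6. Suzuki–Miyaura coupling of F6 with 3-methylbut-2-enylboronic acid pinacol ester would follow, using Pd(OAc)2, K3PO4, THF/H2O and a bulky biarylphosphine chosen to favour bond formation at the γ-carbon of the allyl unit. This would give 7.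

Step 6. Oxidative addition at bromides flanked by a triisopropylsilyloxy group and the acetate-bearing carbon may be slow. The second coupling may stall, protodebromination may compete, and some bond formation at the substituted allyl terminus or alkene migration into conjugation may occur. The fallback uses the smaller, symmetric allyl group and builds the prenyl ends by metathesis. It sets out from 12 and comes back at 15. Twofold Stille coupling with allyltributylstannane (Pd(PPh3)4, DMF, 100 °C) would give methyl 2-[2,6-diallyl-3,5-bis(triisopropylsilyloxy)phenyl]acetate F7. Cross-metathesis of F7 with excess 2-methylbut-2-ene (second-generation Grubbs catalyst, CH2Cl2, 40 °C) would give 15.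

## Further compounds

F1 | step 10 | methyl 2-bromo-2-[2,6-dibromo-3,5-bis(triisopropylsilyloxy)phenyl]acetate (racemic) | COC(=O)C(Br)c1c(Br)c(O[Si](C(C)C)(C(C)C)C(C)C)cc(O[Si](C(C)C)(C(C)C)C(C)C)c1Br
F2 | step 10 | methyl 2-[2,6-dibromo-3,5-bis(triisopropylsilyloxy)phenyl]-2-[2-(2-methylbut-3-en-2-yl)-3,5-bis(triisopropylsilyloxy)phenoxy]acetate (racemic) | C=CC(C)(C)c1c(O[Si](C(C)C)(C(C)C)C(C)C)cc(O[Si](C(C)C)(C(C)C)C(C)C)cc1OC(C(=O)OC)c1c(Br)c(O[Si](C(C)C)(C(C)C)C(C)C)cc(O[Si](C(C)C)(C(C)C)C(C)C)c1Br
F3 | step 10 | 2-[2,6-dibromo-3,5-bis(triisopropylsilyloxy)phenyl]-2-[2-(2-methylbut-3-en-2-yl)-3,5-bis(triisopropylsilyloxy)phenoxy]acetaldehyde (racemic) | C=CC(C)(C)c1c(O[Si](C(C)C)(C(C)C)C(C)C)cc(O[Si](C(C)C)(C(C)C)C(C)C)cc1OC(C=O)c1c(Br)c(O[Si](C(C)C)(C(C)C)C(C)C)cc(O[Si](C(C)C)(C(C)C)C(C)C)c1Br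
F4 | step 10 | 2-[2,6-dibromo-3,5-bis(triisopropylsilyloxy)phenyl]-7-(2-methylbut-3-en-2-yl)-4,6-bis(triisopropylsilyloxy)-1-benzofuran | C=CC(C)(C)c1c(O[Si](C(C)C)(C(C)C)C(C)C)cc(O[Si](C(C)C)(C(C)C)C(C)C)c2cc(-c3c(Br)c(O[Si](C(C)C)(C(C)C)C(C)C)cc(O[Si](C(C)C)(C(C)C)C(C)C)c3Br)oc12
F5 | step 8 | methyl 2-hydroxy-2-[2,6-bis(3-methylbut-2-en-1-yl)-3,5-bis(triisopropylsilyloxy)phenyl]acetate (racemic) | COC(=O)C(O)c1c(CC=C(C)C)c(O[Si](C(C)C)(C(C)C)C(C)C)cc(O[Si](C(C)C)(C(C)C)C(C)C)c1CC=C(C)C
F6 | step 3 | 2-bromo-3,5-bis(triisopropylsilyloxy)phenol | Oc1cc(O[Si](C(C)C)(C(C)C)C(C)C)cc(O[Si](C(C)C)(C(C)C)C(C)C)c1Br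
F7 | step 6 | methyl 2-[2,6-diallyl-3,5-bis(triisopropylsilyloxy)phenyl]acetate | COC(=O)Cc1c(CC=C)c(O[Si](C(C)C)(C(C)C)C(C)C)cc(O[Si](C(C)C)(C(C)C)C(C)C)c1CC=C
A1 | alternative 1 | (E)-4-[4,6-bis(methoxymethoxy)-7-(2-methylbut-3-en-2-yl)-1-benzofuran-2-yl]but-3-en-2-one | CC(=O)/C=C/c1cc2c(OCOC)cc(OCOC)c(C(C)(C)C=C)c2o1
A2 | alternative 1 | dimethyl malonate | COC(=O)CC(=O)OC
A3 | alternative 1 | methyl 2-[4,6-bis(methoxymethoxy)-7-(2-methylbut-3-en-2-yl)-1-benzofuran-2-yl]-4,6-dioxocyclohexane-1-carboxylate (racemic, keto form) | COC(=O)C1C(=O)CC(=O)CC1c1cc2c(OCOC)cc(OCOC)c(C(C)(C)C=C)c2o1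
A4 | alternative 2 | methyl 2-{3-acetyl-5-[3,5-bis(methoxymethoxy)-2,6-bis(3-methylbut-2-en-1-yl)phenyl]furan-2-yl}-3,3-dimethylpent-4-enoate (racemic) | COC(=O)C(c1oc(-c2c(CC=C(C)C)c(OCOC)cc(OCOC)c2CC=C(C)C)cc1C(C)=O)C(C)(C)C=C
A5 | alternative 2 | 2-[3,5-bis(methoxymethoxy)-2,6-bis(3-methylbut-2-en-1-yl)phenyl]-7-(2-methylbut-3-en-2-yl)-1-benzofuran-4,6-diol | C=CC(C)(C)c1c(O)cc(O)c2cc(-c3c(CC=C(C)C)c(OCOC)cc(OCOC)c3CC=C(C)C)oc12
A6 | alternative 3 | 3-[4,6-bis(tert-butyldimethylsilyloxy)-7-(2-methylbut-3-en-2-yl)-1-benzofuran-2-yl]-2,4-bis(3-methylbut-2-en-1-yl)cyclobut-2-en-1-one (racemic) | O=C1C(CC=C(C)C)=C(c2cc3c(O[Si](C)(C)C(C)(C)C)cc(O[Si](C)(C)C(C)(C)C)c(C(C)(C)C=C)c3o2)C1CC=C(C)C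
A7 | alternative 3 | (triisopropylsilyloxy)acetylene | C#CO[Si](C(C)C)(C(C)C)C(C)C
A8 | alternative 3 | 3-[4,6-bis(tert-butyldimethylsilyloxy)-7-(2-methylbut-3-en-2-yl)-1-benzofuran-2-yl]-2,4-bis(3-methylbut-2-en-1-yl)-5-(triisopropylsilyloxy)phenol | C=CC(C)(C)c1c(O[Si](C)(C)C(C)(C)C)cc(O[Si](C)(C)C(C)(C)C)c2cc(-c3c(CC=C(C)C)c(O)cc(O[Si](C(C)C)(C(C)C)C(C)C)c3CC=C(C)C)oc12
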